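At 10 h I read this flask, and before charging it I must choose between the reagent charge of 0.960 M and the 1.9 M of the north-east run.

common to all: catalyst 2.4 mM
- east: left-handed substrate 0.24 M; right-handed substrate 0.24 M; reagent 0.48 M; run made earlier
- north-east: left-handed substrate 0.24 M; right-handed substrate 0.24 M; reagent 1.9 M; run made earlier
- south: left-handed substrate 0.48 M; right-handed substrate 0.48 M; reagent 0.96 M; run made earlier
- flask: left-handed substrate 0.24 M; right-handed substrate 0.24 M; reagent 0.960 M; time 10 h

| run | time / h | left-handed substrate / % | right-handed substrate / % |
|---|---|---|---|
| east | 0.833 | 46.2 | 46.8 |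
| east | 1.33 | 45.8 | 45.8 |
| east | 2.00 | 44.3 | 44.7 |
| east | 3.00 | 43.7 | 43.7 |
| east | 4.00 | 43.6 | 43.5 |
| east | 6.00 | 42.9 | 42.6 |
| east | 10.0 | 41.5 | 41.7 |
| north-east | 0.833 | 43.6 | 43.1 |
| north-east | 1.33 | 42.5 | 42.2 |
| north-east | 2.00 | 41.2 | 41.0 |
| north-east | 3.00 | 40.3 | 40.6 |
| north-east | 4.00 | 40.0 | 39.3 |
| north-east | 6.00 | 38.9 | 38.8 |
| north-east | 10.0 | 38.3 | 38.3 |
| south | 0.833 | 45.2 | 45.4 |
| south | 1.50 | 44.2 | 44.3 |
| south | 3.00 | 42.7 | 42.4 |
| south | 5.00 | 41.5 | 41.4 |
| south | 10.0 | 41.2 | 41.1 |

(standard deviation of a reading: 0.3 percentage points)

- catalyst is single-handed; left-handed substrate and right-handed substrate are mirror images of each other, charged as a racemate, each of them at the stated concentration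
- the earlier runs were read with a standard deviation of 0.3 percentage points
- steps under discussion: reagent + catalyst + left-handed substrate -> catalyst + left-handed product; reagent + catalyst + right-handed substrate -> catalyst + right-handed product; left-handed substrate <-> right-handed substrate; reagent -> decomposition product; 2 reagent -> homo dimer
- an excess is the difference of the two amounts in percent of their sum
- an excess is below zero if the other one leads

- part of the left-handed substrate and right-handed substrate charged together that has reacted at 10 h
- excess of left-handed product over right-handed product in the product at 10 h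
- excess of right-handed substrate over left-handed substrate among what is left of the two at 10 h

Let L be the logarithm of one over the fraction of both substrates left. At 10 h, L is 0.184 in the east run and 0.267 in the north-east run, so 3.96 times the reagent gives 1.45 times the L. I read this as reagent pairing with itself to homo dimer: that loss slows as it goes, so late on both runs should stand near the same c(reagent), the larger charge having passed 1.98 more halvings. My rule, for these substrate and catalyst charges read at 10 h, is that each halving the reagent charge passes adds the same amount to L; I call that amount the bite, 0.0416, a reading from runs with a scatter of 0.3 percentage points.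

This flask has one halving more than the east run, so I reckon L at 0.226 and c at 20.2%. The north-east run reacted 23.4% for twice this flask's reagent, so I stay at 0.960 M. Its substrates read 38.3% and 38.3% at 10.0 h, so I expect eS near zero. Equal substrates can mean an unselective catalyst or fast interconversion, so I commit to no eP and add a product reading.

The forecast gives c 19.8%, a little below mine, with eP 0% and eS 0%, and says “eP's magnitude and sign are essentially unconstrained”.

The flask gives c 20.4%, eP 94.3% and eS 0.0134%.

    reagent + catalyst + left-handed substrate → catalyst + left-handed product (k = 4.10 M⁻² min⁻¹)
    reagent + catalyst + right-handed substrate → catalyst + right-handed product (k = 0.120 M⁻² min⁻¹)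
    left-handed substrate ⇌ right-handed substrate (k = 0.210 min⁻¹)
    reagent → decomposition product (k = 4.30 × 10⁻⁵ min⁻¹)
    2 reagent → homo dimer (k = 0.0350 M⁻¹ min⁻¹)

The flask's L of 0.228 counts 5.49 bites. Catalyst enters both substrate steps but not the step to homo dimer, so for the neighbour charged with 9.6 × 10⁻⁴ M of catalyst I scale the bite to 0.0167. The same count of bites then gives c 8.73%. That neighbour stands at c 9.51% and eP 94.3%, with 1.8% of its reagent left, against 1.2% in this flask.

The readings were computed on assumed constants; the scatter is artificial.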